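Readings and results were computed from invented constants; noise was put on by code.

Leave the flask alone. It is stirred, closed and isothermal, and you read it at 25 min.

| flask | J | X | remark | time |
|---|---|---|---|---|
| gamma | 0.050 M | 0.095 M | run made earlier |  |
| beta | 0.075 M | 0.095 M | run made earlier |  |
| flask | 0.10 M | 0.0950 M |  | 25 min |

| run | time / min | Z / % | E / % | D / % | L / % | J / % | Q / % |
|---|---|---|---|---|---|---|---|
| gamma | 2.00 | 3.2 | 30.8 | 38.1 | 4.6 | 16.1 | 7.5 |
| gamma | 5.00 | 6.0 | 38.9 | 30.5 | 1.5 | 1.4 | 21.5 |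
| gamma | 10.0 | 5.0 | 39.7 | 15.9 | 0.1 | 2.9 | 39.2 |
| gamma | 15.0 | 3.9 | 40.0 | 9.5 | 0 | 0 | 45.0 |
| gamma | 20.0 | 3.6 | 38.9 | 8.0 | 0.4 | 0 | 50.0 |
| beta | 2.00 | 6.7 | 28.4 | 38.2 | 3.8 | 17.4 | 8.1 |
| beta | 5.00 | 4.8 | 36.1 | 33.7 | 1.3 | 1.2 | 24.7 |
| beta | 10.0 | 4.8 | 37.3 | 19.0 | 0 | 1.0 | 39.9 |
| beta | 15.0 | 4.2 | 37.2 | 11.4 | 0 | 0 | 50.1 |
| beta | 20.0 | 0.9 | 34.6 | 7.7 | 0.3 | 0.6 | 51.9 |

(standard deviation of a reading: 1 percentage point)
- the species in which most of what was charged as J, at 25 min sits (D / Z / L / J / E / Q)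
- the largest share itself, whichever of these holds it, in percent of the J charged
- on the list of suspects stand: Z -> D; J + X <-> L; X + L -> E; J -> D; J <-> Z; D <-> Q

In both earlier runs J read 0% and 0% at 15.0 min, so expect to count where it went. Each E costs two X, one to make L from J and one to turn L into E. So I count X turnovers, and the X ceiling, the charge of X over twice the charge of J, caps the E share at 47.5% in this flask, where X would be the limiting reagent if J went to E and nowhere else.

At 15.0 min, E had used 42.1% of the X in the gamma run and 58.7% in the beta run. One more equal step in J gives my estimate of 75.4%, hence E near 35.8%. Taking off the 11.6% of D and Z last read in the gamma run, I expect Q near 52.6%. The forecast, reasoning that “each E takes two X”, says Q at 55%, a little above mine. Don't alter the X charge: both earlier runs had 0.095 M, and my step in J rests on that.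

The flask gives Q at 58.6%, with E at 31.7%.

    Z → D (k = 0.0296 /min)
    J + X ⇌ L (K = 9.80 /M, k = 6.51 /M/min)
    X + L → E (k = 27.3 /M/min)
    J → D (k = 0.500 /min)
    J ⇌ Z (K = 29.2, k = 0.0559 /min)
    D ⇌ Q (K = 14.0, k = 0.149 /min)

That E is 66.7% of the ceiling, and X stands at 33.2% of its charge. A neighbouring flask charged with 0.24 M of X has a ceiling of 120%. Its E reaches 63.8%, which is 53.2% of that ceiling, and its X stands at 46.8%. There the forecast's answer would turn: E holds the most, ahead of Q at 31.2%.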